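Ring B atoms carry isocoumarin locants (C1, O2, C3, C4, C4a, C5–C8, C8a); ring C atoms carry primed locants.

**Plan**
- Retrosynthesis: cut the lactone O2–C1 bond (enol lactonisation), then the C8a–C4a bond of ring B (aldol of an opened 4-methoxy-2-pyrone), then C5–CH2Ar (enolate benzylation) and C5–C4a (Claisen acylation of the pyrone methyl group).
- Enabling feature: ring B (C4a, C5, C6, C7, C8, C8a) bears 8-OMe and a free 6-OH meta to each other, with the carboxyl carbon C1 on C8a. This is the imprint of an opened 4-methoxy-2-pyrone, and C5 lies between C6 and C4a, both carbonyl carbons before folding.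
- Ring C (2'-OMe, 4'-OH, benzylic carbon on C1') shows the same imprint, so it is built first from the same pyrone and turned into a benzylic bromide.
- Forward order: ring C (steps 1–5), pyrone ketone (step 6), benzylation at C5 (step 7), ring B by pyrone opening and aldol aromatisation (step 8), lactone ring A with loss of the ketal and the MOM group (step 9).
- Stereochemistry: the target has no stereocentre; the one sp3 centre of the key-step precursor is racemic and becomes the aromatic C5.

Key step: step 8

Remark: the ethylene ketal of ethyl acetoacetate, ethyl (2-methyl-1,3-dioxolan-2-yl)acetate, is taken as a purchased material.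
Remark: the ring C phenol is carried as its methoxymethyl (MOM) ether, so that one acid treatment removes it together with the ketal at the end.

**Step 1**
Reactants: 1 4-methoxy-6-methyl-2H-pyran-2-one (2 equiv, the second equivalent acts as base and is recovered); 2 methyl methoxyacetate
Product: 3 4-methoxy-6-(3-methoxy-2-oxopropyl)-2H-pyran-2-one
Conditions: LiN(iPr)2 (2 equiv), THF, −78 °C; then 2, −78 → −20 °C; AcOH
Reagents that add atoms: none
Why: The lithiated 6-methyl group of 1 is a vinylogous ester enolate that should be C-acylated by the ester in a Claisen condensation, the second equivalent of the anion taking up the more acidic product.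

**Step 2**
Reactants: 3 4-methoxy-6-(3-methoxy-2-oxopropyl)-2H-pyran-2-one
Product: 5 methyl 4-hydroxy-2-methoxy-6-(methoxymethyl)benzoate, via ring-opened keto ester 4 (not isolated)
Conditions: KOH, MeOH, reflux; then 1 M HCl
Reagents that add atoms: methanol, CO
Why: Methoxide opens the pyrone at its carbonyl and the ester α-carbon of the resulting enolate condenses with the methoxyacetyl ketone, the known ring opening and aldol aromatisation of 6-(2-oxoalkyl)-4-methoxy-2-pyrones, which leaves the pyrone 4-OMe ortho to the ester and the ring oxygen as the para phenol.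

**Step 3**
Reactants: 5 methyl 4-hydroxy-2-methoxy-6-(methoxymethyl)benzoate
Product: 6 methyl 2-methoxy-4-(methoxymethoxy)-6-(methoxymethyl)benzoate
Conditions: NaH, MOMCl, DMF, 0 °C → rt
Reagents that add atoms: chloromethyl methyl ether (MOMCl), COCCl
Why: Williamson-type O-alkylation of the sodium phenoxide gives an acetal that should withstand hydride, the Appel reaction and hot methanolic KOH and is removed by acid in step 9.

**Step 4**
Reactants: 6 methyl 2-methoxy-4-(methoxymethoxy)-6-(methoxymethyl)benzoate
Product: 7 [2-methoxy-4-(methoxymethoxy)-6-(methoxymethyl)phenyl]methanol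
Conditions: LiAlH4, THF, 0 °C → rt; then H2O, aq. NaOH
Reagents that add atoms: none
Why: Hydride reduction of a benzoate ester to the benzylic alcohol, with the ethers and the MOM acetal inert to LiAlH4.

**Step 5**
Reactants: 7 [2-methoxy-4-(methoxymethoxy)-6-(methoxymethyl)phenyl]methanol
Product: 8 2-(bromomethyl)-1-methoxy-5-(methoxymethoxy)-3-(methoxymethyl)benzene
Conditions: CBr4, PPh3, CH2Cl2, 0 °C; quick filtration through silica, used at once
Reagents that add atoms: carbon tetrabromide, BrC(Br)(Br)Br
Why: The Appel reaction converts the benzylic alcohol into the bromide under neutral conditions that spare the MOM acetal, and the electron-rich bromide is taken straight into step 7 without storage.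

**Step 6**
Reactants: 1 4-methoxy-6-methyl-2H-pyran-2-one (2 equiv, the second equivalent acts as base and is recovered); 9 ethyl (2-methyl-1,3-dioxolan-2-yl)acetate
Product: 10 4-methoxy-6-[3-(2-methyl-1,3-dioxolan-2-yl)-2-oxopropyl]-2H-pyran-2-one
Conditions: LiN(iPr)2 (2 equiv), THF, −78 °C; then 9, −78 → −20 °C; AcOH
Reagents that add atoms: none
Why: Claisen acylation of the lithiated pyrone methyl group as in step 1, run without free amide base so that ester 9 is not enolised with loss of the ketal oxygen.

**Step 7**
Reactants: 10 4-methoxy-6-[3-(2-methyl-1,3-dioxolan-2-yl)-2-oxopropyl]-2H-pyran-2-one; 8 2-(bromomethyl)-1-methoxy-5-(methoxymethoxy)-3-(methoxymethyl)benzene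
Product: 11 rac-4-methoxy-6-{1-[2-methoxy-4-(methoxymethoxy)-6-(methoxymethyl)phenyl]-4-(2-methyl-1,3-dioxolan-2-yl)-3-oxobutan-2-yl}-2H-pyran-2-one
Conditions: NaH, THF, 0 °C; then freshly made 8, 0 °C → rt
Reagents that add atoms: none
Why: The methylene between pyrone C6 and the ketone is the only doubly activated position, and its sodium enolate should be C-benzylated by the reactive bromide (alkylation of a β-dicarbonyl-type enolate), the new stereocentre forming as a racemate that step 8 erases.

**Step 8**
Reactants: 11 rac-4-methoxy-6-{1-[2-methoxy-4-(methoxymethoxy)-6-(methoxymethyl)phenyl]-4-(2-methyl-1,3-dioxolan-2-yl)-3-oxobutan-2-yl}-2H-pyran-2-one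
Product: 13 methyl 4-hydroxy-6-methoxy-3-{[2-methoxy-4-(methoxymethoxy)-6-(methoxymethyl)phenyl]methyl}-2-[(2-methyl-1,3-dioxolan-2-yl)methyl]benzoate, via ring-opened keto ester 12 (not isolated)
Conditions: KOH, MeOH, reflux; then AcOH to pH 6
Reagents that add atoms: methanol, CO
Why: Methoxide adds to the pyrone carbonyl and the ring opens to the enolate of keto ester 12, whose extended enolate is nucleophilic at the ester α-carbon (future C8a); this carbon attacks the ketone next to the ketal-bearing CH2 (future C4a), and loss of water followed by enolisation of the C6 carbonyl aromatises ring B. The closest known reaction is the base-induced opening and aldol aromatisation of 6-(2-oxoalkyl)-4-methoxy-2-pyrones to methyl 4-hydroxy-2-methoxybenzoates, already used in step 2. Ring B closes by a 6-(enolendo)-exo-trig aldol addition that forms the C8a–C4a bond. No stereocentre is created, and the racemic centre of 11 becomes the aromatic C5. The step needs aldol rather than Claisen folding and attack on the right carbonyl: the benzyl group on C5 makes the Claisen product (C5 onto the ester) a quaternary triketone that cannot aromatise and can only revert, the third carbonyl is masked as the dioxolane, and attack of C8a on the C6 carbonyl would give a four-membered ring. The pyrone 4-OMe ends as 8-OMe and the ring oxygen as the free 6-OH, so the two oxygens need no later differentiation.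

**Step 9**
Reactants: 13 methyl 4-hydroxy-6-methoxy-3-{[2-methoxy-4-(methoxymethoxy)-6-(methoxymethyl)phenyl]methyl}-2-[(2-methyl-1,3-dioxolan-2-yl)methyl]benzoate
Product: 15 6-hydroxy-5-{[4-hydroxy-2-methoxy-6-(methoxymethyl)phenyl]methyl}-8-methoxy-3-methyl-1H-isochromen-1-one, via keto ester diphenol 14 (not isolated)
Conditions: 2 M aq. HCl, THF–MeOH, 50 °C; evaporate; TsOH·H2O (cat.), toluene, 80 °C
Reagents that add atoms: water, O
Why: Aqueous acid hydrolyses the dioxolane and the MOM acetal, and the freed ketone then closes through its enol onto the neighbouring methyl ester with loss of methanol (acid-catalysed enol lactonisation of a 2-(2-oxopropyl)benzoate to a 3-methylisocoumarin), while the benzylic methyl ether, meta to both ring C oxygens, should be stable.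

**Compound list**
1 | 4-methoxy-6-methyl-2H-pyran-2-one | COc1cc(C)oc(=O)c1 | starting material
2 | methyl methoxyacetate | COCC(=O)OC | starting material
3 | 4-methoxy-6-(3-methoxy-2-oxopropyl)-2H-pyran-2-one | COCC(=O)Cc1cc(OC)cc(=O)o1 | intermediate
4 | methyl (2E)-3,8-dimethoxy-5,7-dioxooct-2-enoate | COC(=O)/C=C(/OC)CC(=O)CC(=O)COC | intermediate
5 | methyl 4-hydroxy-2-methoxy-6-(methoxymethyl)benzoate | COCc1cc(O)cc(OC)c1C(=O)OC | intermediate
6 | methyl 2-methoxy-4-(methoxymethoxy)-6-(methoxymethyl)benzoate | COCOc1cc(COC)c(C(=O)OC)c(OC)c1 | intermediate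
7 | [2-methoxy-4-(methoxymethoxy)-6-(methoxymethyl)phenyl]methanol | COCOc1cc(COC)c(CO)c(OC)c1 | intermediate
8 | 2-(bromomethyl)-1-methoxy-5-(methoxymethoxy)-3-(methoxymethyl)benzene | COCOc1cc(COC)c(CBr)c(OC)c1 | intermediate
9 | ethyl (2-methyl-1,3-dioxolan-2-yl)acetate | CCOC(=O)CC1(C)OCCO1 | starting material
10 | 4-methoxy-6-[3-(2-methyl-1,3-dioxolan-2-yl)-2-oxopropyl]-2H-pyran-2-one | COc1cc(=O)oc(CC(=O)CC2(C)OCCO2)c1 | intermediate
11 | rac-4-methoxy-6-{1-[2-methoxy-4-(methoxymethoxy)-6-(methoxymethyl)phenyl]-4-(2-methyl-1,3-dioxolan-2-yl)-3-oxobutan-2-yl}-2H-pyran-2-one (racemate) | COc1cc(=O)oc(C(Cc2c(COC)cc(OCOC)cc2OC)C(=O)CC2(C)OCCO2)c1 | intermediate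
12 | methyl (2E)-3-methoxy-6-{[2-methoxy-4-(methoxymethoxy)-6-(methoxymethyl)phenyl]methyl}-8-(2-methyl-1,3-dioxolan-2-yl)-5,7-dioxooct-2-enoate (racemate) | COC(=O)/C=C(/OC)CC(=O)C(Cc1c(COC)cc(OCOC)cc1OC)C(=O)CC1(C)OCCO1 | intermediate
13 | methyl 4-hydroxy-6-methoxy-3-{[2-methoxy-4-(methoxymethoxy)-6-(methoxymethyl)phenyl]methyl}-2-[(2-methyl-1,3-dioxolan-2-yl)methyl]benzoate | COC(=O)c1c(OC)cc(O)c(Cc2c(COC)cc(OCOC)cc2OC)c1CC1(C)OCCO1 | intermediate
14 | methyl 4-hydroxy-3-{[4-hydroxy-2-methoxy-6-(methoxymethyl)phenyl]methyl}-6-methoxy-2-(2-oxopropyl)benzoate | COC(=O)c1c(OC)cc(O)c(Cc2c(COC)cc(O)cc2OC)c1CC(C)=O | intermediate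
15 | 6-hydroxy-5-{[4-hydroxy-2-methoxy-6-(methoxymethyl)phenyl]methyl}-8-methoxy-3-methyl-1H-isochromen-1-one | COCc1cc(O)cc(OC)c1Cc1c(O)cc(OC)c2c(=O)oc(C)cc12 | target

**Step count**
Total step count: 9. Longest linear sequence: 8 steps (steps 1–5, 7, 8, 9); step 6 is a one-step side branch.

**Steps most likely to fail**

Step 8. Methoxide may cleave the α-branched β-dicarbonyl unit by a retro-Claisen reaction before or after ring opening. The opened chain may also rest as its unreactive 1,3-diketone enolate, or close through the CH2 next to the ketal onto the methoxy-bearing enoate carbon instead of through C8a. The fallback folds ring B before the benzyl group is present and sets out from 10.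
- Treated with KOH in MeOH as in step 2, 10 should give methyl 4-hydroxy-2-methoxy-6-[(2-methyl-1,3-dioxolan-2-yl)methyl]benzoate F1, the unbranched and directly precedented case.
- Bromination with NBS in MeCN at 0 °C is expected mainly next to the side chain (para to the methoxy group, ortho to the hydroxyl, as in halogenation of orsellinate esters) and should give methyl 3-bromo-4-hydroxy-6-methoxy-2-[(2-methyl-1,3-dioxolan-2-yl)methyl]benzoate F2. The site of bromination would have to be confirmed.
- Bromide 8 is converted with Zn dust and LiCl in THF into {[2-methoxy-4-(methoxymethoxy)-6-(methoxymethyl)phenyl]methyl}zinc bromide F3.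
- Negishi coupling of F2 with an excess of F3 (Pd(OAc)2, SPhos, THF, slow addition to allow for the free phenol) comes back to the route at 13.

Step 7. The ambident enolate of 10 may be alkylated on oxygen or twice on carbon, and the bromide may be consumed by self-condensation before it meets the enolate. The fallback reverses the order of the two bond formations and sets out from 1 and 8.
- Pyrone 1 is lithiated with LiN(iPr)2 in THF at −78 °C and alkylated with 8, which should give 4-methoxy-6-{2-[2-methoxy-4-(methoxymethoxy)-6-(methoxymethyl)phenyl]ethyl}-2H-pyran-2-one F4. This carbanion reacts only at carbon and at low temperature.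
- Ester 9 is converted with MeNHOMe·HCl and iPrMgCl in THF into N-methoxy-N-methyl-2-(2-methyl-1,3-dioxolan-2-yl)acetamide F5.
- F4 is deprotonated at the CH2 next to the pyrone ring with LiN(iPr)2 at −78 °C and acylated with F5, whose stable tetrahedral adduct releases the ketone only on work-up; this comes back to the route at 11.

Step 5. The 2,4-dioxygenated benzylic bromide may ionise during formation or handling and alkylate the electron-rich ring of a second molecule, giving oligomers. The fallback avoids any benzylic halide and sets out from 7.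
- Oxidation with MnO2 in CH2Cl2 should give 2-methoxy-4-(methoxymethoxy)-6-(methoxymethyl)benzaldehyde F6.
- Knoevenagel condensation of F6 with 10 (piperidine, AcOH, toluene, removal of water) should give 4-methoxy-6-{1-[2-methoxy-4-(methoxymethoxy)-6-(methoxymethyl)phenyl]-4-(2-methyl-1,3-dioxolan-2-yl)-3-oxobut-1-en-2-yl}-2H-pyran-2-one F7 as an E/Z mixture.
- Conjugate reduction of F7 with Hantzsch ester (diethyl 2,6-dimethyl-1,4-dihydropyridine-3,5-dicarboxylate) comes back to the route at 11, so that steps 5 and 7 are both bypassed.

**Further compounds**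
F1 | step 8 | methyl 4-hydroxy-2-methoxy-6-[(2-methyl-1,3-dioxolan-2-yl)methyl]benzoate | COC(=O)c1c(OC)cc(O)cc1CC1(C)OCCO1
F2 | step 8 | methyl 3-bromo-4-hydroxy-6-methoxy-2-[(2-methyl-1,3-dioxolan-2-yl)methyl]benzoate | COC(=O)c1c(OC)cc(O)c(Br)c1CC1(C)OCCO1
F3 | step 8 | {[2-methoxy-4-(methoxymethoxy)-6-(methoxymethyl)phenyl]methyl}zinc bromide | COCOc1cc(COC)c(C[Zn]Br)c(OC)c1
F4 | step 7 | 4-methoxy-6-{2-[2-methoxy-4-(methoxymethoxy)-6-(methoxymethyl)phenyl]ethyl}-2H-pyran-2-one | COc1cc(=O)oc(CCc2c(COC)cc(OCOC)cc2OC)c1
F5 | step 7 | N-methoxy-N-methyl-2-(2-methyl-1,3-dioxolan-2-yl)acetamide | CON(C)C(=O)CC1(C)OCCO1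
F6 | step 5 | 2-methoxy-4-(methoxymethoxy)-6-(methoxymethyl)benzaldehyde | COCOc1cc(COC)c(C=O)c(OC)c1
F7 | step 5 | 4-methoxy-6-{1-[2-methoxy-4-(methoxymethoxy)-6-(methoxymethyl)phenyl]-4-(2-methyl-1,3-dioxolan-2-yl)-3-oxobut-1-en-2-yl}-2H-pyran-2-one (E/Z mixture) | COc1cc(=O)oc(C(=Cc2c(COC)cc(OCOC)cc2OC)C(=O)CC2(C)OCCO2)c1
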